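## Retrosynthetic overview

1. Labels: ring A = resorcinol ring; B = catechol ring fused to the seven-membered ring; C = six-membered ring between A and D; D = central phenol ring; E = pendant catechol; C7 = CH2 on A; C8 = CH between B and D; C9 = CH bearing E; C10 = CH2 on D. Ring-D carbons: D1 (bears C10), D2 (CH), D3 (C–O), D4 (CH), D5 (bonded to ring A), D6 (bears C8).
2. Feature used: ring D holds one oxygen only, on D3, para to D6 and between the CH carbons D2 and D4, and the D5–D6 edge is shared with ring C. This is the pattern left by a cyclohexenone annulated onto C1/C2 of a 1-tetralone (ring A, C7, C8, D6, D5), so the target goes back through O-demethylation and dehydrogenation to a ring-D cyclohexenone.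
3. Key disconnection: the cyclohexenone is opened at D4=D5 (aldol condensation, ring D) and at D6–D1 (Michael addition, seven-membered ring). This gives a 3-aryl-6,8-dimethoxy-1-tetralone whose ring-B aryl group carries the C9–C10 chain ending in an E methyl enone. The congested A–D aryl–aryl bond needs no cross-coupling, because it is already the bond from ring A to the tetralone carbonyl carbon.
4. The enone comes from an aldehyde and an acetonyl ylide, and ring C from Friedel–Crafts acylation of a butanoic acid on ring A. C9 comes from rhodium-catalysed arylation of a ring-B enal, run while D5 is still an ester, since a tetralone enolate would add 5-exo to C9 of the enal. C8 comes from rhodium-catalysed arylation of a ring-A butenoate with an ortho-bromo ring-B boronic acid.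
5. Ring order: C (step 8), then the seven-membered ring and ring D in one flask (step 11), with ring D aromatised in step 12. Rings A, B and E are bought.

Key step: step 11

Assumption: (1S,4S)-2,5-diphenylbicyclo[2.2.2]octa-2,5-diene on rhodium is taken to deliver the aryl group to the α-si face of E-configured acceptors, the sense that gives the (S)-adduct with cyclohex-2-enone. Both ligand enantiomers are commercial, so the antipode would be used if a model run showed the opposite sense.

## Route

Step 1
Reactants: 1 (3,5-dimethoxyphenyl)acetic acid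
Product: 2 2-(3,5-dimethoxyphenyl)ethanol
Conditions: BH3·THF (1.5 equiv), THF, 0 °C to rt; then H2O
Reagents that add atoms: none
Why: Borane reduction of a carboxylic acid is fast and chemoselective, so the acid should go cleanly to the primary alcohol while the aryl methyl ethers stay intact.

Step 2
Reactants: 2 2-(3,5-dimethoxyphenyl)ethanol; 3 methyl (triphenylphosphoranylidene)acetate
Product: 5 methyl (E)-4-(3,5-dimethoxyphenyl)but-2-enoate, via arylacetaldehyde 4 (not isolated)
Conditions: IBX (1.3 equiv), 3 (1.5 equiv), DMSO, rt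
Reagents that add atoms: none
Why: In this one-pot IBX oxidation–Wittig olefination the enolisable arylacetaldehyde is trapped as it forms, the stabilised ylide should give the E-enoate, and the absence of base keeps the double bond from moving into conjugation with ring A.

Step 3
Reactants: 6 1,2-dibromo-4,5-dimethoxybenzene
Product: 8 (2-bromo-4,5-dimethoxyphenyl)boronic acid, via lithium aryltriisopropoxyborate 7 (not isolated)
Conditions: B(OiPr)3 (1.3 equiv), n-BuLi (1.05 equiv, added last), THF–toluene, –78 °C; then 1 M HCl, rt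
Reagents that add atoms: triisopropyl borate, CC(C)OB(OC(C)C)OC(C)C; water, O
Why: Single bromine–lithium exchange with in situ borate quench captures the ortho-bromoaryllithium before it can lose LiBr to an aryne, and the anionic borate formed resists a second exchange.

Step 4
Reactants: 5 methyl (E)-4-(3,5-dimethoxyphenyl)but-2-enoate; 8 (2-bromo-4,5-dimethoxyphenyl)boronic acid
Product: 9 methyl (3R)-3-(2-bromo-4,5-dimethoxyphenyl)-4-(3,5-dimethoxyphenyl)butanoate
Conditions: [RhCl(C2H4)2]2 (2.5 mol %), (1S,4S)-2,5-diphenylbicyclo[2.2.2]octa-2,5-diene (5.5 mol %), KOH (0.2 equiv), 8 (2.5 equiv), dioxane–H2O 10:1, 40 °C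
Reagents that add atoms: none
Why: In this Hayashi–Miyaura asymmetric 1,4-addition the aryl–rhodium species held by the C2-symmetric diene should insert the E-enoate at its α-si face and so set C8 as R, while monovalent rhodium leaves the C–Br bond alone and the borate-buffered medium is too weakly basic to deconjugate 5.

Step 5
Reactants: 9 methyl (3R)-3-(2-bromo-4,5-dimethoxyphenyl)-4-(3,5-dimethoxyphenyl)butanoate; 10 (E)-2-(3,3-diethoxyprop-1-en-1-yl)-4,4,5,5-tetramethyl-1,3,2-dioxaborolane
Product: 12 methyl (3R)-3-{4,5-dimethoxy-2-[(E)-3-oxoprop-1-en-1-yl]phenyl}-4-(3,5-dimethoxyphenyl)butanoate, via diethyl acetal 11 (not isolated)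
Conditions: Pd(OAc)2 (3 mol %), SPhos (6 mol %), K3PO4 (2 equiv), THF–H2O 10:1, 60 °C; then 1 M HCl, THF, rt
Reagents that add atoms: water, O
Why: Suzuki–Miyaura coupling with a dialkylbiarylphosphine ligand copes with hindered electron-rich aryl bromides and keeps the E-alkenyl geometry, mild acid then unmasks the enal, and C8 carries no acidic hydrogen that could be lost.

Step 6
Reactants: 12 methyl (3R)-3-{4,5-dimethoxy-2-[(E)-3-oxoprop-1-en-1-yl]phenyl}-4-(3,5-dimethoxyphenyl)butanoate; 13 (3,4-dimethoxyphenyl)boronic acid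
Product: 15 methyl (3R)-3-{2-[(1R)-1-(3,4-dimethoxyphenyl)-3-hydroxypropyl]-4,5-dimethoxyphenyl}-4-(3,5-dimethoxyphenyl)butanoate, via diarylpropanal 14 (not isolated)
Conditions: [RhCl(C2H4)2]2 (2.5 mol %), (1S,4S)-2,5-diphenylbicyclo[2.2.2]octa-2,5-diene (5.5 mol %), KOH (0.2 equiv), 13 (2 equiv), MeOH–H2O 10:1, 30 °C; then NaBH4 (1.5 equiv), 0 °C
Reagents that add atoms: none
Why: In this Hayashi–Miyaura asymmetric 1,4-addition to a β-aryl enal, where diene–rhodium catalysts favour 1,4- over 1,2-addition, insertion at the α-si face under catalyst control should set C9 as R, and NaBH4 in the same flask stores the aldehyde as the alcohol without touching the methyl ester.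

Step 7
Reactants: 15 methyl (3R)-3-{2-[(1R)-1-(3,4-dimethoxyphenyl)-3-hydroxypropyl]-4,5-dimethoxyphenyl}-4-(3,5-dimethoxyphenyl)butanoate
Product: 16 (3R)-3-{2-[(1R)-1-(3,4-dimethoxyphenyl)-3-hydroxypropyl]-4,5-dimethoxyphenyl}-4-(3,5-dimethoxyphenyl)butanoic acid
Conditions: LiOH·H2O (3 equiv), THF–MeOH–H2O, rt; then 1 M HCl to pH 3
Reagents that add atoms: lithium hydroxide, [Li+].[OH-]
Why: Saponification of an unhindered methyl ester is routine, and neither C8 (β to the carboxyl group) nor C9 is acidic enough to epimerise.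

Step 8
Reactants: 16 (3R)-3-{2-[(1R)-1-(3,4-dimethoxyphenyl)-3-hydroxypropyl]-4,5-dimethoxyphenyl}-4-(3,5-dimethoxyphenyl)butanoic acid
Product: 18 (3R)-3-{2-[(1R)-1-(3,4-dimethoxyphenyl)-3-hydroxypropyl]-4,5-dimethoxyphenyl}-6,8-dimethoxy-3,4-dihydronaphthalen-1(2H)-one, via tetralone trifluoroacetate 17 (not isolated)
Conditions: (CF3CO)2O (5 equiv), CF3CO2H–CH2Cl2 1:4, 0 °C to rt; evaporate; K2CO3 (0.2 equiv), MeOH, 0 °C
Reagents that add atoms: trifluoroacetic anhydride, O=C(OC(=O)C(F)(F)F)C(F)(F)F (its acyl group is carried only by 17)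
Why: In this intramolecular Friedel–Crafts acylation through the mixed trifluoroacetic anhydride, ring A is attacked six-ring-wise at one of its two equivalent carbons ortho and para to methoxy groups, much faster than ring B could give an indanone, while the alcohol is masked in situ as a trifluoroacetate that methanol removes and the lack of a Lewis acid spares the peri methoxy group.

Step 9
Reactants: 18 (3R)-3-{2-[(1R)-1-(3,4-dimethoxyphenyl)-3-hydroxypropyl]-4,5-dimethoxyphenyl}-6,8-dimethoxy-3,4-dihydronaphthalen-1(2H)-one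
Product: 19 (3R)-3-{2-[(1R)-1-(3,4-dimethoxyphenyl)-3-oxopropyl]-4,5-dimethoxyphenyl}-6,8-dimethoxy-3,4-dihydronaphthalen-1(2H)-one
Conditions: Dess–Martin periodinane (1.3 equiv), CH2Cl2, 0 °C to rt
Reagents that add atoms: none
Why: Dess–Martin oxidation stops at the aldehyde under nearly neutral conditions, which avoids aldol chemistry between the new aldehyde and the tetralone.

Step 10
Reactants: 19 (3R)-3-{2-[(1R)-1-(3,4-dimethoxyphenyl)-3-oxopropyl]-4,5-dimethoxyphenyl}-6,8-dimethoxy-3,4-dihydronaphthalen-1(2H)-one; 20 1-(triphenylphosphoranylidene)propan-2-one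
Product: 21 (3R)-3-{2-[(1R,3E)-1-(3,4-dimethoxyphenyl)-5-oxohex-3-en-1-yl]-4,5-dimethoxyphenyl}-6,8-dimethoxy-3,4-dihydronaphthalen-1(2H)-one
Conditions: 20 (2 equiv), toluene, 80 °C
Reagents that add atoms: none
Why: Wittig olefination with this stabilised ylide is E-selective, reacts with the aldehyde but not with the hindered aryl ketone, and needs no added base, so the cascade of step 11 is not triggered early.

Step 11
Reactants: 21 (3R)-3-{2-[(1R,3E)-1-(3,4-dimethoxyphenyl)-5-oxohex-3-en-1-yl]-4,5-dimethoxyphenyl}-6,8-dimethoxy-3,4-dihydronaphthalen-1(2H)-one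
Product: 24 ring-D cyclohexenone hexamethyl ether (epimer mixture at D1/D6), via Michael adduct 22 (not isolated), via ketol 23 (not isolated)
Conditions: KOH (2 equiv), MeOH–THF 3:1, 0.003 M, argon, rt, then 60 °C
Reagents that add atoms: none
Why: Hydroxide and methoxide equilibrate all enolates of 21, and the tetralone enolate, which can form only at D6, adds to the enone β-carbon D1 (7-exo-trig, closing the seven-membered ring) to give 1,5-diketone 22. The methyl ketone enolate carbon D4 then attacks the tetralone carbonyl D5 (6-(enolendo)-exo-trig aldol, closing ring D as ketol 23), and E1cB loss of water gives enone 24, whose conjugation with the electron-rich ring A makes it the thermodynamic sink that draws the reversible earlier steps forward. The closest known reaction type is the Robinson annulation of 1-tetralones to tetrahydrophenanthren-2-ones, run here with the Michael acceptor tied to the donor. The new sp3 centres D6 and D1 are not controlled and need not be, since D6 stays epimerisable and both become sp2 in step 12, whereas C8 and C9 bear no acidic hydrogen and are retained. The step needs the intramolecular Michael addition to win over intermolecular addition, methanol addition and enone deconjugation; the last two are reversible, and the first is suppressed by high dilution and by the ortho-phenylene unit B1–B6, which holds C8 and C9 side by side and leaves only four rotatable bonds in the forming ring.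

Step 12
Reactants: 24 ring-D cyclohexenone hexamethyl ether
Product: 26 ring-D phenol hexamethyl ether, via cyclohexadienone 25 (not isolated)
Conditions: Pd(OCOCF3)2 (5 mol %), 2-(dimethylamino)pyridine (10 mol %), p-TsOH·H2O (20 mol %), O2 (1 atm), DMSO, 80 °C
Reagents that add atoms: none
Why: In this palladium-catalysed aerobic dehydrogenation of a cyclohexenone the divalent palladium enolate forms at D2, the only sp3 α-carbon, β-hydride elimination of the D1 hydrogen gives cross-conjugated dienone 25, which tautomerises at D6 to the phenol, O2 reoxidises zerovalent palladium, and the conditions are too mild to dehydrogenate the C7–C8 bond of ring C.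

Step 13
Reactants: 26 ring-D phenol hexamethyl ether
Product: 27 CNP0306974.2
Conditions: BBr3 (15 equiv), CH2Cl2, –78 °C to rt, argon; then H2O, 0 °C
Reagents that add atoms: none
Why: In boron tribromide ether cleavage each aryl methyl ether is activated at oxygen and demethylated by bromide in an SN2 step at the methyl carbon, which does not touch C8–H or C9–H, and hydrolysis of the aryl borates frees all seven phenols.

## Compound list

1 | (3,5-dimethoxyphenyl)acetic acid | COc1cc(CC(=O)O)cc(OC)c1 | starting material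
2 | 2-(3,5-dimethoxyphenyl)ethanol | COc1cc(CCO)cc(OC)c1 | intermediate
3 | methyl (triphenylphosphoranylidene)acetate | COC(=O)C=P(c1ccccc1)(c1ccccc1)c1ccccc1 | starting material
4 | (3,5-dimethoxyphenyl)acetaldehyde (formed in the flask, step 2) | COc1cc(CC=O)cc(OC)c1 | intermediate
5 | methyl (E)-4-(3,5-dimethoxyphenyl)but-2-enoate | COC(=O)/C=C/Cc1cc(OC)cc(OC)c1 | intermediate
6 | 1,2-dibromo-4,5-dimethoxybenzene | COc1cc(Br)c(Br)cc1OC | starting material
7 | lithium (2-bromo-4,5-dimethoxyphenyl)triisopropoxyborate (formed in the flask, step 3) | [Li+].COc1cc(Br)c(cc1OC)[B-](OC(C)C)(OC(C)C)OC(C)C | intermediate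
8 | (2-bromo-4,5-dimethoxyphenyl)boronic acid | COc1cc(Br)c(cc1OC)B(O)O | intermediate
9 | methyl (3R)-3-(2-bromo-4,5-dimethoxyphenyl)-4-(3,5-dimethoxyphenyl)butanoate | COc1cc(OC)cc(c1)C[C@H](CC(=O)OC)c1cc(OC)c(OC)cc1Br | intermediate
10 | (E)-2-(3,3-diethoxyprop-1-en-1-yl)-4,4,5,5-tetramethyl-1,3,2-dioxaborolane | CCOC(OCC)/C=C/B1OC(C)(C)C(C)(C)O1 | starting material
11 | methyl (3R)-3-{2-[(E)-3,3-diethoxyprop-1-en-1-yl]-4,5-dimethoxyphenyl}-4-(3,5-dimethoxyphenyl)butanoate (formed in the flask, step 5) | COc1cc(OC)cc(c1)C[C@H](CC(=O)OC)c1cc(OC)c(OC)cc1/C=C/C(OCC)OCC | intermediate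
12 | methyl (3R)-3-{4,5-dimethoxy-2-[(E)-3-oxoprop-1-en-1-yl]phenyl}-4-(3,5-dimethoxyphenyl)butanoate | COc1cc(OC)cc(c1)C[C@H](CC(=O)OC)c1cc(OC)c(OC)cc1/C=C/C=O | intermediate
13 | (3,4-dimethoxyphenyl)boronic acid | COc1ccc(B(O)O)cc1OC | starting material
14 | methyl (3R)-3-{2-[(1R)-1-(3,4-dimethoxyphenyl)-3-oxopropyl]-4,5-dimethoxyphenyl}-4-(3,5-dimethoxyphenyl)butanoate (formed in the flask, step 6) | COc1cc(OC)cc(c1)C[C@H](CC(=O)OC)c1cc(OC)c(OC)cc1[C@@H](c1ccc(OC)c(OC)c1)CC=O | intermediate
15 | methyl (3R)-3-{2-[(1R)-1-(3,4-dimethoxyphenyl)-3-hydroxypropyl]-4,5-dimethoxyphenyl}-4-(3,5-dimethoxyphenyl)butanoate | COc1cc(OC)cc(c1)C[C@H](CC(=O)OC)c1cc(OC)c(OC)cc1[C@@H](c1ccc(OC)c(OC)c1)CCO | intermediate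
16 | (3R)-3-{2-[(1R)-1-(3,4-dimethoxyphenyl)-3-hydroxypropyl]-4,5-dimethoxyphenyl}-4-(3,5-dimethoxyphenyl)butanoic acid | COc1cc(OC)cc(c1)C[C@H](CC(=O)O)c1cc(OC)c(OC)cc1[C@@H](c1ccc(OC)c(OC)c1)CCO | intermediate
17 | (3R)-3-(3,4-dimethoxyphenyl)-3-{2-[(2R)-5,7-dimethoxy-4-oxo-1,2,3,4-tetrahydronaphthalen-2-yl]-4,5-dimethoxyphenyl}propyl trifluoroacetate (formed in the flask, step 8) | COc1cc(OC)c2c(c1)C[C@H](CC2=O)c1cc(OC)c(OC)cc1[C@@H](c1ccc(OC)c(OC)c1)CCOC(=O)C(F)(F)F | intermediate
18 | (3R)-3-{2-[(1R)-1-(3,4-dimethoxyphenyl)-3-hydroxypropyl]-4,5-dimethoxyphenyl}-6,8-dimethoxy-3,4-dihydronaphthalen-1(2H)-one | COc1cc(OC)c2c(c1)C[C@H](CC2=O)c1cc(OC)c(OC)cc1[C@@H](c1ccc(OC)c(OC)c1)CCO | intermediate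
19 | (3R)-3-{2-[(1R)-1-(3,4-dimethoxyphenyl)-3-oxopropyl]-4,5-dimethoxyphenyl}-6,8-dimethoxy-3,4-dihydronaphthalen-1(2H)-one | COc1cc(OC)c2c(c1)C[C@H](CC2=O)c1cc(OC)c(OC)cc1[C@@H](c1ccc(OC)c(OC)c1)CC=O | intermediate
20 | 1-(triphenylphosphoranylidene)propan-2-one | CC(=O)C=P(c1ccccc1)(c1ccccc1)c1ccccc1 | starting material
21 | (3R)-3-{2-[(1R,3E)-1-(3,4-dimethoxyphenyl)-5-oxohex-3-en-1-yl]-4,5-dimethoxyphenyl}-6,8-dimethoxy-3,4-dihydronaphthalen-1(2H)-one (key-step precursor) | COc1cc(OC)c2c(c1)C[C@H](CC2=O)c1cc(OC)c(OC)cc1[C@@H](c1ccc(OC)c(OC)c1)C/C=C/C(C)=O | intermediate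
22 | Michael adduct: seven-membered ring closed by the D6–D1 bond, tetralone ketone kept, D1 bears CH2C(O)CH3; C8 R, C9 R, D1/D6 mixed (formed in the flask, step 11) | COc1cc(OC)c2c(c1)C[C@H]1c3cc(OC)c(OC)cc3[C@@H](c3ccc(OC)c(OC)c3)CC(CC(C)=O)C1C2=O | intermediate
23 | ketol: ring D closed, tertiary OH on D5, ketone on D3; C8 R, C9 R (formed in the flask, step 11) | COc1cc(OC)c2c(c1)C[C@H]1c3cc(OC)c(OC)cc3[C@@H](c3ccc(OC)c(OC)c3)CC3CC(=O)CC2(O)C31 | intermediate
24 | ring-D cyclohexenone hexamethyl ether: C=O on D3, D4=D5 conjugated with ring A, D1-H and D6-H sp3 (epimer mixture); C8 R, C9 R (key-step product) | COc1cc(OC)c2c(c1)C[C@H]1c3cc(OC)c(OC)cc3[C@@H](c3ccc(OC)c(OC)c3)CC3CC(=O)C=C2C31 | intermediate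
25 | cross-conjugated cyclohexadienone: D1=D2 and D4=D5, D6-H sp3 (formed in the flask, step 12) | COc1cc(OC)c2c(c1)C[C@H]1c3cc(OC)c(OC)cc3[C@@H](c3ccc(OC)c(OC)c3)CC3=CC(=O)C=C2C31 | intermediate
26 | ring-D phenol hexamethyl ether: free OH on D3; C8 S, C9 R (same spatial arrangement, the C8 descriptor changes only because D6 is now aromatic) | COc1cc(OC)c2c(c1)C[C@H]1c3cc(OC)c(OC)cc3[C@@H](c3ccc(OC)c(OC)c3)Cc3cc(O)cc-2c31 | intermediate
27 | CNP0306974.2, heptaphenol; C8 S, C9 R | Oc1cc(O)c2c(c1)C[C@H]1c3cc(O)c(O)cc3[C@@H](c3ccc(O)c(O)c3)Cc3cc(O)cc-2c31 | target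

## Step count and risks

Total step count: 13. Longest linear sequence: 12 (steps 1, 2, 4–13). Step 3 is the side branch.

**Step 11.** Closure of the seven-membered ring may be too slow, so that intermolecular Michael addition (oligomerisation) and reversible enone deconjugation take over. The aldol condensation may also stall at the hindered, electron-rich tetralone carbonyl.

The fallback sets out from 19 and returns at 24. It closes the seven-membered ring by an aldol condensation and builds ring D by an intermolecular annulation.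
- KOH in dilute MeOH condenses the aldehyde carbon D1 with the tetralone carbon D6. This gives the seven-membered-ring 2-alkylidene-1-tetralone F1, whose conjugated enone is the thermodynamic sink.
- Ethyl acetoacetate with NaOEt in refluxing EtOH adds to D1 and condenses with D5, as is known for 2-alkylidene- and 2-arylidene-1-tetralones. This gives the ethyl cyclohexenonecarboxylate F2.
- Aqueous KOH in EtOH at reflux, then acidification and warming, saponifies and decarboxylates the β-keto ester to 24.

**Step 4.** Protodeboronation of the ortho-bromo boronic acid may outrun transmetalation and insertion. The double bond of the acceptor may migrate into conjugation with ring A, and facial selectivity may erode.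

The fallback sets out from 2 and 6 and returns at 9. It uses an auxiliary-controlled cuprate addition.
- Alcohol 2 is oxidised with IBX to aldehyde 4.
- Aldehyde 4 is olefinated with (S)-3-[(diethoxyphosphoryl)acetyl]-4-phenyloxazolidin-2-one (Horner–Wadsworth–Emmons reaction, LiCl, iPr2NEt, MeCN) to the N-enoyl imide F3.
- The aryl Grignard reagent from 6 (iPrMgCl·LiCl, THF, –15 °C) is added with CuBr·SMe2 at –40 °C. It attacks the magnesium-chelated s-cis imide on the face away from the auxiliary phenyl group, giving the conjugate adduct F4 with C8 R.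
- NaOMe in MeOH at 0 °C gives 9 and releases the auxiliary.

**Step 6.** Insertion may be slow at the crowded β-carbon next to the ortho sec-alkyl group. 1,2-Addition to the aldehyde may compete, and double stereodifferentiation with C8 may be mismatched.

The fallback sets out from 9 and returns at 15.
- Mizoroki–Heck coupling of 9 with (S)-3-acryloyl-4-phenyloxazolidin-2-one (Pd(OAc)2, P(o-tol)3, Et3N, MeCN, 85 °C) gives the N-cinnamoyl-type imide F5.
- (3,4-Dimethoxyphenyl)magnesium bromide with CuBr·SMe2 (THF–Me2S, –40 °C) adds on the face away from the auxiliary phenyl group, giving the 3,3-diarylpropanoyl imide F6 with C9 R.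
- LiBH4 (Et2O, 1 equiv H2O, 0 °C) cleaves the imide reductively faster than it attacks the methyl ester and gives 15.

## Further compounds

F1 | step 11 | seven-membered-ring 2-alkylidene-1-tetralone (D6=D1 double bond, C8 and C9 arranged as in 19) | COc1cc(OC)c2c(c1)C[C@H]1c3cc(OC)c(OC)cc3[C@@H](c3ccc(OC)c(OC)c3)CC=C1C2=O
F2 | step 11 | ethyl cyclohexenonecarboxylate (24 bearing CO2Et on D2) | COc1cc(OC)c2c(c1)C[C@H]1c3cc(OC)c(OC)cc3[C@@H](c3ccc(OC)c(OC)c3)CC3C(C(=O)OCC)C(=O)C=C2C31
F3 | step 4 | (4S)-3-[(2E)-4-(3,5-dimethoxyphenyl)but-2-enoyl]-4-phenyl-1,3-oxazolidin-2-one | O=C(/C=C/Cc1cc(OC)cc(OC)c1)N1[C@@H](c2ccccc2)COC1=O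
F4 | step 4 | (4S)-3-[(3R)-3-(2-bromo-4,5-dimethoxyphenyl)-4-(3,5-dimethoxyphenyl)butanoyl]-4-phenyl-1,3-oxazolidin-2-one | COc1cc(OC)cc(c1)C[C@H](CC(=O)N1[C@@H](c2ccccc2)COC1=O)c1cc(OC)c(OC)cc1Br
F5 | step 6 | methyl (3R)-3-{4,5-dimethoxy-2-[(1E)-3-oxo-3-[(4S)-2-oxo-4-phenyl-1,3-oxazolidin-3-yl]prop-1-en-1-yl]phenyl}-4-(3,5-dimethoxyphenyl)butanoate | COc1cc(OC)cc(c1)C[C@H](CC(=O)OC)c1cc(OC)c(OC)cc1/C=C/C(=O)N1[C@@H](c2ccccc2)COC1=O
F6 | step 6 | methyl (3R)-3-{2-[(1R)-1-(3,4-dimethoxyphenyl)-3-oxo-3-[(4S)-2-oxo-4-phenyl-1,3-oxazolidin-3-yl]propyl]-4,5-dimethoxyphenyl}-4-(3,5-dimethoxyphenyl)butanoate | COc1cc(OC)cc(c1)C[C@H](CC(=O)OC)c1cc(OC)c(OC)cc1[C@@H](c1ccc(OC)c(OC)c1)CC(=O)N1[C@@H](c2ccccc2)COC1=O
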